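**Reagent left.** What remains of the reagent at the end of a run is where the reckoning starts.

the same everywhere: temperature 80 °C

| charge | substrate | reagent | remark | time |
|---|---|---|---|---|
| birch | 1.5 M | 3 M | run made earlier |  |
| alder | 0.50 M | 3 M | run made earlier |  |
| north-west | 1.0 M | 2.00 M |  | 20 h |
| east | 1.0 M | 3.00 M |  | 20 h |
| north | 1.0 M | 1.50 M |  | 20 h |
| west | 1.0 M | 0.800 M |  | 20 h |

| run | time / h | target / % | side product / % |
|---|---|---|---|
| birch | 2.50 | 38.8 | 14.2 |
| birch | 5.00 | 61.6 | 18.8 |
| birch | 8.00 | 74.2 | 18.4 |
| birch | 10.0 | 75.1 | 17.9 |
| birch | 12.0 | 78.7 | 18.1 |
| alder | 1.00 | 9.2 | 8.8 |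
| alder | 2.00 | 31.5 | 15.1 |
| alder | 3.00 | 47.7 | 19.4 |
| alder | 6.00 | 69.7 | 24.5 |
| alder | 12.0 | 75.2 | 23.5 |

(standard deviation of a reading: 1 percentage point)

* ranking by share of target in all that became target or side product, from high to low, at 20 h (north-west / east / north / west)
* the share of target in all that became target or side product of the flask you put first, at 20 h
* the share of target in all that became target or side product of the flask you put last, at 20 h

**The fork.** At 1.00 h the alder run reads 8.8% side product beside 9.2% target, but at 12.0 h it reads 23.5% beside 75.2%: side product comes early, target late. So follow one substrate molecule. I suppose that once reacted it meets a fork, where reagent takes it to side product or it goes on unaided to target, and that target costs one reagent and side product two.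

**Two ways.** Divide side product per target by the mean reagent, the mean of charge and remainder. The last alder reading has mean reagent 2.69 M and gives 0.116 M⁻¹. The last birch reading, at a lower 2.14 M, gives 0.108 M⁻¹. That gap is about what a scatter of 1 percentage point does to a reading of 18.1%, so I trust their mean, 0.112 M⁻¹: the fork constant, side product made per target made for each mole per litre of reagent present, a selectivity factor. The target share is then one over one plus fork constant times mean reagent.

**My reckoning.** Substrate is equal in the four flasks, so the share should rise as the reagent charge falls, from east to west. With birch's reagent cost per substrate, east has mean reagent 2.43 M and a share of 78.7%. In west, reagent is the limiting reagent, with 0.800 M charged against 1.0 M of substrate. Scaling alder's early loss of substrate gives reagent an estimated half-life near 5.61 h, shorter than the 20 h of the run, so for west I take the mean of the charge and zero, which gives 95.7%.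

The forecast gives west > north > north-west > east, with 86% (79% to 92%) first and 79% (76% to 82%) last, holding that “the share improves as the reagent-to-substrate ratio falls”; its first figure is lower than mine.

**Result.** The flasks give west > north > north-west > east, with west at 95.1% and east at 78.0%.

    substrate + reagent → intermediate A (k = 0.00330 M⁻¹ min⁻¹, Ea = 100 kJ mol⁻¹)
    reagent + intermediate A → side product (k = 0.00690 M⁻¹ min⁻¹, Ea = 84.0 kJ mol⁻¹)
    intermediate A → intermediate B (k = 0.0570 min⁻¹, Ea = 103 kJ mol⁻¹)
    intermediate B → target (k = 0.0210 min⁻¹, Ea = 108 kJ mol⁻¹)
    (constants at 80 °C)

**Neighbour flask.** West kept 13% of its reagent, so its mean was 0.450 M, and the fork constant then gives 95.2%. Now charge the neighbour of west with 2.0 M of reagent, all else held. It keeps 44% of that charge, so its mean reagent is 1.44 M and the fork constant gives 86.1%. The neighbour flask stands at 85.6%, with 84.1% target and 14.1% side product.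

(The earlier runs and the new flask come from a simulation for substances that don't exist, noise included.)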